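## Retrosynthetic overview

1. Target 21 ⇐ penta-O-benzyl dimer 20 by global hydrogenolysis of five benzyl ethers.
2. 20 ⇐ 4-arylflav-3-ene 18 by hydroboration–oxidation of C3=C4, which sets C3 and C4 together from C2.
3. 18 ⇐ flavanone 14 + aryl bromide 9: the interflavan C4–C6 bond joins two electrophilic carbons, the C4 carbonyl of 14 (made nucleophilic as the diazo carbon of its tosylhydrazone) and the C6–Br carbon of 9, under Pd catalysis.
4. 14 ⇐ chromone 12 (pyranone ring closed from acetophenone 10) by enantioselective conjugate arylation with 13.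
5. 9 ⇐ racemic flavan-3-one 8 by dynamic kinetic resolution ⇐ nitrochromene 5 from 2 + 3. Ring order: lower pyran ring (step 2), upper pyranone ring (step 5); all benzene rings are bought in.

Assumption: the sense of induction of the chiral catalysts in steps 4 and 6 is assigned by analogy with simpler substrates; if either is opposite, the mirror-image ligand set is used and nothing else changes.

## Route

Step 1
Reactants: 1 4-(benzyloxy)-2-hydroxybenzaldehyde
Product: 2 4-(benzyloxy)-5-bromo-2-hydroxybenzaldehyde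
Conditions: NBS (1.05 equiv), MeCN, 0 °C to rt
Reagents that add atoms: N-bromosuccinimide, O=C1CCC(=O)N1Br
Why: Electrophilic aromatic bromination goes to C5, para to the free phenol and ortho to the benzyloxy group, as in the known 5-bromination of 2-hydroxy-4-alkoxybenzaldehydes; no stereocenter is formed.

Step 2
Reactants: 2 4-(benzyloxy)-5-bromo-2-hydroxybenzaldehyde; 3 (E)-1,2-bis(benzyloxy)-4-(2-nitroethenyl)benzene
Product: 5 rac-7-(benzyloxy)-2-[3,4-bis(benzyloxy)phenyl]-6-bromo-3-nitro-2H-chromene, via nitroaldol adduct 4 (not isolated)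
Conditions: DABCO (0.5 equiv), MeCN, 60 °C
Reagents that add atoms: none
Why: Domino oxa-Michael/Henry (nitroaldol)/dehydration closes the lower pyran ring, the nitronate carbon (future C3) attacking the aldehyde carbon (future C4); C2 is formed racemic on purpose because it is resolved dynamically in step 4.

Step 3
Reactants: 5 rac-7-(benzyloxy)-2-[3,4-bis(benzyloxy)phenyl]-6-bromo-3-nitro-2H-chromene
Product: 8 rac-7-(benzyloxy)-2-[3,4-bis(benzyloxy)phenyl]-6-bromochroman-3-one, via oxime 6 (not isolated), via imine 7 (not isolated)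
Conditions: Fe powder (6 equiv), AcOH/H2O (9:1), 90 °C
Reagents that add atoms: water, O
Why: Iron/acetic acid reduction of a conjugated nitroalkene to the ketone (reductive Nef-type conversion, as for arylnitropropenes) proceeds through the oxime and imine, which hydrolyse in the aqueous acid; aryl bromide and benzyl ethers are inert, and C2 stays racemic, which is what step 4 needs.

Step 4
Reactants: 8 rac-7-(benzyloxy)-2-[3,4-bis(benzyloxy)phenyl]-6-bromochroman-3-one
Product: 9 (2S,3S)-7-(benzyloxy)-2-[3,4-bis(benzyloxy)phenyl]-6-bromochroman-3-ol (2,3-cis)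
Conditions: RuCl2[(R)-xylbinap][(R)-daipen] (1 mol%), KOtBu (10 mol%), H2 (8 atm), i-PrOH/THF (3:1), 25 °C
Reagents that add atoms: none
Why: Proposed new method: the C2–H of the flavan-3-one (alpha to the ketone, benzylic and alpha to oxygen) is acidic enough for KOtBu to racemise C2 faster than the chiral ruthenium hydride reduces the ketone, and the catalyst reduces one enantiomer with hydride delivered anti to the 2-aryl group, giving the 2,3-cis (2S,3S) alcohol; the closest known reaction is the Noyori dynamic-kinetic-resolution hydrogenation of 2-alkoxy- and 2-arylcyclohexanones to cis alcohols.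

Step 5
Reactants: 10 1-[4-(benzyloxy)-2-hydroxyphenyl]ethan-1-one
Product: 12 7-(benzyloxy)-4H-chromen-4-one, via enaminone 11 (not isolated)
Conditions: Me2NCH(OMe)2 (2 equiv), toluene, 100 °C; then conc. HCl, CH2Cl2, 40 °C
Reagents that add atoms: N,N-dimethylformamide dimethyl acetal, COC(OC)N(C)C
Why: Standard chromone synthesis: condensation of the methyl ketone with the formamide acetal gives the enaminone, and acid-promoted conjugate addition of the phenol with loss of dimethylamine closes the upper pyranone ring; no stereocenter is formed.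

Step 6
Reactants: 12 7-(benzyloxy)-4H-chromen-4-one; 13 [4-(benzyloxy)phenyl]boronic acid
Product: 14 (2S)-7-(benzyloxy)-2-[4-(benzyloxy)phenyl]chroman-4-one
Conditions: Pd(OCOCF3)2 (5 mol%), (R)-t-BuPyOx (6 mol%), NH4PF6 (30 mol%), H2O (5 equiv), ClCH2CH2Cl, 60 °C
Reagents that add atoms: none
Why: Palladium-catalysed enantioselective conjugate addition of an arylboronic acid to a chromone (pyridine-oxazoline ligand) sets C2 by ligand control; the (2S)-flavanone has the same spatial arrangement as C2 (R) of the target's upper unit, and the neutral conditions avoid the base-induced ring-opening racemisation of flavanones.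

Step 7
Reactants: 14 (2S)-7-(benzyloxy)-2-[4-(benzyloxy)phenyl]chroman-4-one; 15 4-methylbenzenesulfonohydrazide; 9 (2S,3S)-7-(benzyloxy)-2-[3,4-bis(benzyloxy)phenyl]-6-bromochroman-3-ol
Product: 18 (2S,3S)-7-(benzyloxy)-6-{(2S)-7-(benzyloxy)-2-[4-(benzyloxy)phenyl]-2H-chromen-4-yl}-2-[3,4-bis(benzyloxy)phenyl]chroman-3-ol, via tosylhydrazone 16 (not isolated), via diazo compound 17 (not isolated)
Conditions: 14 (1.3 equiv), TsNHNH2 (1.35 equiv), 1,4-dioxane, 60 °C, 3 h; then 9 (1.0 equiv), Pd2(dba)3 (2.5 mol%), XPhos (10 mol%), LiOtBu (5 equiv), 80 °C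
Reagents that add atoms: none
Why: Barluenga cross-coupling: the tosylhydrazone turns the electrophilic C4 carbonyl carbon into a nucleophilic diazo carbon that attacks the aryl–palladium bromide (divalent palladium, from oxidative addition of zerovalent palladium into the C6–Br bond of 9), carbene migratory insertion makes the C4–C6 bond and beta-hydride elimination from C3 gives the C3=C4 alkene; no stereocenter is formed, C2 of the upper unit is no longer alpha to a carbonyl, and the lower unit cannot epimerise because its 4'-oxygen is benzylated.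

Step 8
Reactants: 18 (2S,3S)-7-(benzyloxy)-6-{(2S)-7-(benzyloxy)-2-[4-(benzyloxy)phenyl]-2H-chromen-4-yl}-2-[3,4-bis(benzyloxy)phenyl]chroman-3-ol
Product: 20 (2R,3S,4S)-7-(benzyloxy)-4-{(2S,3S)-7-(benzyloxy)-2-[3,4-bis(benzyloxy)phenyl]-3-hydroxychroman-6-yl}-2-[4-(benzyloxy)phenyl]chroman-3-ol (2,3-trans-3,4-trans), via organoborane 19 (not isolated)
Conditions: BH3·THF (5 equiv), THF, 0 °C to rt; then 3 M NaOH, 30% H2O2, 0 °C to rt
Reagents that add atoms: hydrogen peroxide, OO
Why: Hydroboration–oxidation, as known for flav-3-enes: borane adds syn with boron at the less substituted C3 from the face anti to the 2-aryl group, so the C3–O bond (oxidation with retention) is trans to the 2-aryl group and the hydrogen delivered to C4 on the same face leaves the C4 aryl trans to the 3-OH and cis to the 2-aryl group, setting C3 and C4 in one step.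

Step 9
Reactants: 20 (2R,3S,4S)-7-(benzyloxy)-4-{(2S,3S)-7-(benzyloxy)-2-[3,4-bis(benzyloxy)phenyl]-3-hydroxychroman-6-yl}-2-[4-(benzyloxy)phenyl]chroman-3-ol
Product: 21 (2R,3S,4R)-4-[(2S,3S)-2-(3,4-dihydroxyphenyl)-3,7-dihydroxychroman-6-yl]-2-(4-hydroxyphenyl)chroman-3,7-diol (target)
Conditions: H2 (1 atm), Pd(OH)2/C (20 wt%), THF/MeOH (1:1), rt
Reagents that add atoms: none
Why: Catalytic hydrogenolysis removes the five O-benzyl groups while the interflavan C–C bond and the pyran C–O bonds survive, as in standard proanthocyanidin end-games; no stereocenter is touched (the C4 descriptor changes from S to R only through CIP priorities).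

## Compound list

1 | 4-(benzyloxy)-2-hydroxybenzaldehyde | O=Cc1ccc(OCc2ccccc2)cc1O | starting material
2 | 4-(benzyloxy)-5-bromo-2-hydroxybenzaldehyde | O=Cc1cc(Br)c(OCc2ccccc2)cc1O | intermediate
3 | (E)-1,2-bis(benzyloxy)-4-(2-nitroethenyl)benzene | [O-][N+](=O)/C=C/c1ccc(OCc2ccccc2)c(OCc2ccccc2)c1 | starting material
4 | 7-(benzyloxy)-2-[3,4-bis(benzyloxy)phenyl]-6-bromo-3-nitrochroman-4-ol (racemic, diastereomer mixture) | OC1c2cc(Br)c(OCc3ccccc3)cc2OC(c2ccc(OCc3ccccc3)c(OCc3ccccc3)c2)C1[N+](=O)[O-] | intermediate (not isolated)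
5 | rac-7-(benzyloxy)-2-[3,4-bis(benzyloxy)phenyl]-6-bromo-3-nitro-2H-chromene | [O-][N+](=O)C1=Cc2cc(Br)c(OCc3ccccc3)cc2OC1c1ccc(OCc2ccccc2)c(OCc2ccccc2)c1 | intermediate
6 | rac-7-(benzyloxy)-2-[3,4-bis(benzyloxy)phenyl]-6-bromochroman-3-one oxime | ON=C1Cc2cc(Br)c(OCc3ccccc3)cc2OC1c1ccc(OCc2ccccc2)c(OCc2ccccc2)c1 | intermediate (not isolated)
7 | rac-7-(benzyloxy)-2-[3,4-bis(benzyloxy)phenyl]-6-bromochroman-3-imine | N=C1Cc2cc(Br)c(OCc3ccccc3)cc2OC1c1ccc(OCc2ccccc2)c(OCc2ccccc2)c1 | intermediate (not isolated)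
8 | rac-7-(benzyloxy)-2-[3,4-bis(benzyloxy)phenyl]-6-bromochroman-3-one | O=C1Cc2cc(Br)c(OCc3ccccc3)cc2OC1c1ccc(OCc2ccccc2)c(OCc2ccccc2)c1 | intermediate
9 | (2S,3S)-7-(benzyloxy)-2-[3,4-bis(benzyloxy)phenyl]-6-bromochroman-3-ol (2,3-cis) | Brc1cc2c(cc1OCc1ccccc1)O[C@@H](c1ccc(OCc3ccccc3)c(OCc3ccccc3)c1)[C@@H](O)C2 | intermediate
10 | 1-[4-(benzyloxy)-2-hydroxyphenyl]ethan-1-one | CC(=O)c1ccc(OCc2ccccc2)cc1O | starting material
11 | (E)-1-[4-(benzyloxy)-2-hydroxyphenyl]-3-(dimethylamino)prop-2-en-1-one | CN(C)/C=C/C(=O)c1ccc(OCc2ccccc2)cc1O | intermediate (not isolated)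
12 | 7-(benzyloxy)-4H-chromen-4-one | O=c1ccoc2cc(OCc3ccccc3)ccc12 | intermediate
13 | [4-(benzyloxy)phenyl]boronic acid | OB(O)c1ccc(OCc2ccccc2)cc1 | starting material
14 | (2S)-7-(benzyloxy)-2-[4-(benzyloxy)phenyl]chroman-4-one | c1ccccc1COc1ccc([C@H]2Oc3cc(OCc4ccccc4)ccc3C(=O)C2)cc1 | intermediate
15 | 4-methylbenzenesulfonohydrazide | Cc1ccc(cc1)S(=O)(=O)NN | starting material
16 | N'-{(2S)-7-(benzyloxy)-2-[4-(benzyloxy)phenyl]chroman-4-ylidene}-4-methylbenzenesulfonohydrazide | c1ccccc1COc1ccc([C@H]2Oc3cc(OCc4ccccc4)ccc3C(=NNS(=O)(=O)c3ccc(C)cc3)C2)cc1 | intermediate (not isolated)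
17 | (2S)-7-(benzyloxy)-2-[4-(benzyloxy)phenyl]-4-diazochroman | c1ccccc1COc1ccc([C@H]2Oc3cc(OCc4ccccc4)ccc3C(=[N+]=[N-])C2)cc1 | intermediate (not isolated)
18 | (2S,3S)-7-(benzyloxy)-6-{(2S)-7-(benzyloxy)-2-[4-(benzyloxy)phenyl]-2H-chromen-4-yl}-2-[3,4-bis(benzyloxy)phenyl]chroman-3-ol | c1ccccc1COc1ccc([C@H]2Oc3cc(OCc4ccccc4)ccc3C(c3cc4c(cc3OCc3ccccc3)O[C@@H](c3ccc(OCc5ccccc5)c(OCc5ccccc5)c3)[C@@H](O)C4)=C2)cc1 | intermediate
19 | bis-borane adduct of 18: BH2 on C3 of the upper unit trans to the 2-aryl group, hydrogen added to C4 on the same face, lower 3-oxygen as O–BH2; same spatial arrangement as 20 | c1ccccc1COc1ccc([C@H]2Oc3cc(OCc4ccccc4)ccc3[C@@H](c3cc4c(cc3OCc3ccccc3)O[C@@H](c3ccc(OCc5ccccc5)c(OCc5ccccc5)c3)[C@@H](OB)C4)[C@@H]2B)cc1 | intermediate (not isolated)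
20 | (2R,3S,4S)-7-(benzyloxy)-4-{(2S,3S)-7-(benzyloxy)-2-[3,4-bis(benzyloxy)phenyl]-3-hydroxychroman-6-yl}-2-[4-(benzyloxy)phenyl]chroman-3-ol (2,3-trans-3,4-trans upper unit, 2,3-cis lower unit) | c1ccccc1COc1ccc([C@H]2Oc3cc(OCc4ccccc4)ccc3[C@@H](c3cc4c(cc3OCc3ccccc3)O[C@@H](c3ccc(OCc5ccccc5)c(OCc5ccccc5)c3)[C@@H](O)C4)[C@@H]2O)cc1 | intermediate
21 | (2R,3S,4R)-4-[(2S,3S)-2-(3,4-dihydroxyphenyl)-3,7-dihydroxychroman-6-yl]-2-(4-hydroxyphenyl)chroman-3,7-diol, i.e. guibourtinidol-(4α→6)-ent-epifisetinidol | Oc1ccc([C@H]2Oc3cc(O)ccc3[C@@H](c3cc4c(cc3O)O[C@@H](c3ccc(O)c(O)c3)[C@@H](O)C4)[C@@H]2O)cc1 | target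

## Step count and risks

Total steps: 9. Longest linear sequence: 7 (steps 1, 2, 3, 4, 7, 8, 9); the upper unit (steps 5, 6) joins at step 7.

Most likely to fail, first: step 7. The aryl bromide is hindered and electron-rich, the diazo compound can collapse to the 4-unsubstituted flavene (Bamford–Stevens), and at 80 °C the 2-aryl-2H-chromene product could lose C2 integrity by reversible electrocyclic ring opening. The fallback sets out from 14 and comes back at 18. Flavanone 14 is condensed with 2,4,6-triisopropylbenzenesulfonohydrazide (MeOH, cat. HCl, rt) to the 2,4,6-triisopropylbenzenesulfonylhydrazone F1. n-BuLi (2.2 equiv, THF, −78 °C to 0 °C, Shapiro reaction) converts it into the (2S)-4-lithio-2H-chromene F2, in which the former carbonyl carbon is a true vinyl carbanion. ZnCl2 gives the alkenylzinc chloride F3, which is added slowly to 9 with Pd2(dba)3/SPhos in THF at 25–40 °C (Negishi coupling; the free secondary hydroxyl is tolerated under slow addition) to give 18 without ever heating the chromene.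

Second: step 4. The dynamic kinetic resolution is untested on flavan-3-ones; racemisation may be too slow or the cis selectivity or ee insufficient. The fallback sets out from 2 (with 3) and comes back at 9, setting C2 before the ketone is formed. 2 and 3 are combined under a chiral pyrrolidine-type secondary amine/acid co-catalyst (enantioselective oxa-Michael/Henry, product enriched by crystallisation) to give the (2S)-nitrochromene F4. NaBH4 (THF/MeOH, 0 °C) reduces the nitroalkene to the (2S)-3-nitrochroman F5. NaOMe followed by buffered aqueous TiCl3/NH4OAc (McMurry variant of the Nef reaction) gives the (2S)-flavan-3-one F6. LiBH(s-Bu)3 (THF, −78 °C) attacks anti to the 2-aryl group and gives 9.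

Third: step 8. The C3 borane sits beta to the ring oxygen and could eliminate with ring opening, and the alkene is trisubstituted and flanked by a bulky aryl group. The fallback sets out from 18 and comes back at 20 without any carbon–boron intermediate. Dimethyldioxirane (acetone/CH2Cl2, −40 °C) epoxidises C3=C4 anti to the 2-aryl group to give the 3,4-epoxide F7, which is used crude because it is acid-labile. Hydrogenolysis of its benzylic C4–O bond over Raney Ni (H2, 1 atm, EtOH, rt) proceeds with retention at C4 (nickel, unlike palladium), so hydrogen takes the place of the epoxide oxygen and the same 2,3-trans-3,4-trans alcohol 20 results; any partly debenzylated material converges on 21 in step 9.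

## Further compounds

F1 | step 7 | N'-{(2S)-7-(benzyloxy)-2-[4-(benzyloxy)phenyl]chroman-4-ylidene}-2,4,6-tri(propan-2-yl)benzenesulfonohydrazide | c1ccccc1COc1ccc([C@H]2Oc3cc(OCc4ccccc4)ccc3C(=NNS(=O)(=O)c3c(C(C)C)cc(C(C)C)cc3C(C)C)C2)cc1
F2 | step 7 | (2S)-7-(benzyloxy)-2-[4-(benzyloxy)phenyl]-4-lithio-2H-chromene | c1ccccc1COc1ccc([C@H]2Oc3cc(OCc4ccccc4)ccc3C([Li])=C2)cc1
F3 | step 7 | {(2S)-7-(benzyloxy)-2-[4-(benzyloxy)phenyl]-2H-chromen-4-yl}zinc chloride | c1ccccc1COc1ccc([C@H]2Oc3cc(OCc4ccccc4)ccc3C([Zn]Cl)=C2)cc1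
F4 | step 4 | (2S)-7-(benzyloxy)-2-[3,4-bis(benzyloxy)phenyl]-6-bromo-3-nitro-2H-chromene | Brc1cc2c(cc1OCc1ccccc1)O[C@@H](c1ccc(OCc3ccccc3)c(OCc3ccccc3)c1)C([N+](=O)[O-])=C2
F5 | step 4 | (2S)-7-(benzyloxy)-2-[3,4-bis(benzyloxy)phenyl]-6-bromo-3-nitrochroman (C3 epimer mixture) | Brc1cc2c(cc1OCc1ccccc1)O[C@@H](c1ccc(OCc3ccccc3)c(OCc3ccccc3)c1)C([N+](=O)[O-])C2
F6 | step 4 | (2S)-7-(benzyloxy)-2-[3,4-bis(benzyloxy)phenyl]-6-bromochroman-3-one | Brc1cc2c(cc1OCc1ccccc1)O[C@@H](c1ccc(OCc3ccccc3)c(OCc3ccccc3)c1)C(=O)C2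
F7 | step 8 | 3,4-epoxide of 18 with the oxirane oxygen on the face anti to the 2-aryl group of the upper unit | c1ccccc1COc1ccc([C@H]2Oc3cc(OCc4ccccc4)ccc3[C@@]4(c3cc5c(cc3OCc3ccccc3)O[C@@H](c3ccc(OCc6ccccc6)c(OCc6ccccc6)c3)[C@@H](O)C5)[C@@H]2O4)cc1
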